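## Retrosynthetic overview

1. Lepadin H ⇐ Boc/TBS removal ⇐ Mitsunobu esterification with (2E,4E)-octa-2,4-dienoic acid, inverting C3 of an N-Boc all-cis 2-methyldecahydroquinolin-3-ol.
2. All-cis decahydroquinolinol ⇐ face-selective hydrogenation of a 3-hydroxy-2-methyl-5-alkyl-5,6,7,8-tetrahydroquinoline; the C5 stereocentre directs C2, C3, C4a and C8a.
3. Tetrahydroquinolinol ⇐ intramolecular oxazole–olefin Diels–Alder (Kondrat'eva) reaction of a 2-(4-vinylalkyl)-5-ethoxy-4-methyloxazole; the carbocycle and the pyridine ring close in the same operation.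
4. Cycloaddition precursor ⇐ Cu-catalysed asymmetric allylic alkylation (sets C5) of an oxazole allyl bromide (hexenoic acid + alanine ester + dibromobutene) with a Grignard reagent from (R)-1,2-epoxypentane (C5′ from the chiral pool).

Assumption: (R)-1,2-epoxypentane, Schwartz's reagent and both Taniaphos enantiomers are bought; the Taniaphos enantiomer used in step 7 is the one that gives the 4S product, fixed by one test reaction.

## Route

Step 1
Reactants: 1 (R)-2-propyloxirane; 2 allylmagnesium bromide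
Product: 3 (R)-oct-7-en-4-ol
Conditions: CuI (10 mol %), THF, −30 → 0 °C; aq NH4Cl
Reagents that add atoms: none
Why: Cu-catalysed Grignard epoxide opening (SN2) at the unsubstituted CH2 leaves the chiral-pool stereocentre untouched, so the R carbinol (the future C5′) is carried over.

Step 2
Reactants: 3 (R)-oct-7-en-4-ol
Product: 4 tert-butyl(dimethyl){[(4R)-oct-7-en-4-yl]oxy}silane
Conditions: TBSCl, imidazole, DMF, rt
Reagents that add atoms: tert-butyldimethylsilyl chloride, CC(C)(C)[Si](C)(C)Cl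
Why: Standard silyl ether protection keeps this secondary alcohol distinct from the ring C3–OH that is esterified in step 11.

Step 3
Reactants: 4 tert-butyl(dimethyl){[(4R)-oct-7-en-4-yl]oxy}silane
Product: 6 {[(4R)-8-bromooctan-4-yl]oxy}(tert-butyl)dimethylsilane, via alkylzirconocene chloride 5 (not isolated)
Conditions: Cp2Zr(H)Cl, CH2Cl2, rt; then NBS, 0 °C
Reagents that add atoms: N-bromosuccinimide, O=C1CCC(=O)N1Br
Why: Hydrozirconation places Zr on the terminal carbon (anti-Markovnikov) and bromination of the C–Zr bond gives the primary bromide under neutral conditions that spare the TBS ether.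

Step 4
Reactants: 7 hex-5-enoic acid; 8 DL-alanine ethyl ester hydrochloride
Product: 9 ethyl N-(hex-5-enoyl)-DL-alaninate
Conditions: EDC·HCl, HOBt (cat.), Et3N, CH2Cl2, 0 °C → rt
Reagents that add atoms: none
Why: Carbodiimide amide coupling; the alanine stereocentre is irrelevant because it becomes the sp2 C4 of the oxazole.

Step 5
Reactants: 9 ethyl N-(hex-5-enoyl)-DL-alaninate
Product: 10 5-ethoxy-4-methyl-2-(pent-4-en-1-yl)-1,3-oxazole
Conditions: P2O5, CHCl3, reflux
Reagents that add atoms: none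
Why: Robinson–Gabriel-type cyclodehydration of an N-acyl α-amino ester gives the 5-alkoxyoxazole, as in the classical vitamin B6 oxazole synthesis.

Step 6
Reactants: 10 5-ethoxy-4-methyl-2-(pent-4-en-1-yl)-1,3-oxazole; 11 (E)-1,4-dibromobut-2-ene
Product: 12 2-[(4E)-6-bromohex-4-en-1-yl]-5-ethoxy-4-methyl-1,3-oxazole
Conditions: Grubbs II (3 mol %), 11 (3 equiv), CH2Cl2, 40 °C
Reagents that add atoms: none
Why: Olefin cross-metathesis of a terminal alkene with excess symmetrical dibromobutene gives the (E)-allyl bromide (E:Z about 9:1) and the weakly basic oxazole does not poison the Ru carbene.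

Step 7
Reactants: 6 {[(4R)-8-bromooctan-4-yl]oxy}(tert-butyl)dimethylsilane; 12 2-[(4E)-6-bromohex-4-en-1-yl]-5-ethoxy-4-methyl-1,3-oxazole
Product: 14 2-[(4S,9R)-9-{[tert-butyl(dimethyl)silyl]oxy}-4-ethenyldodecyl]-5-ethoxy-4-methyl-1,3-oxazole, via alkylmagnesium bromide 13 (not isolated)
Conditions: Mg, Et2O, rt; then 12, CuBr·SMe2 (3 mol %), Taniaphos (3.6 mol %), CH2Cl2, −78 °C
Reagents that add atoms: none
Why: Copper-catalysed asymmetric allylic alkylation delivers the primary alkyl Grignard to the γ-carbon of the (E)-allyl bromide (SN2′), creating the future C5 stereocentre as S under catalyst control (about 90 % ee expected, so roughly 95:5 dr against the fixed remote R centre) and unveiling the terminal vinyl dienophile.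

Step 8
Reactants: 14 2-[(4S,9R)-9-{[tert-butyl(dimethyl)silyl]oxy}-4-ethenyldodecyl]-5-ethoxy-4-methyl-1,3-oxazole
Product: 16 (5S)-5-[(5R)-5-{[tert-butyl(dimethyl)silyl]oxy}octyl]-2-methyl-5,6,7,8-tetrahydroquinolin-3-ol, via oxa-bridged cycloadduct 15 (not isolated)
Conditions: 1,2-dichlorobenzene (0.02 M), 200 °C, sealed tube
Reagents that add atoms: none
Why: Intramolecular oxazole–olefin Diels–Alder reaction (Kondrat'eva pyridine synthesis) in which the four-atom tether forces oxazole C2 onto the internal alkene carbon so that the carbocycle and the azine ring close together, and the bridged adduct aromatises irreversibly by bridge opening and loss of ethanol, leaving the bridge oxygen as the 3-OH next to the 2-methyl group while the C5 stereocentre is a spectator.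

Step 9
Reactants: 16 (5S)-5-[(5R)-5-{[tert-butyl(dimethyl)silyl]oxy}octyl]-2-methyl-5,6,7,8-tetrahydroquinolin-3-ol
Product: 18 tert-butyl (2S,3S,4aS,5S,8aR)-5-[(5R)-5-{[tert-butyl(dimethyl)silyl]oxy}octyl]-3-hydroxy-2-methyloctahydroquinoline-1(2H)-carboxylate, via free decahydroquinolinol 17 (not isolated)
Conditions: H2 (60 bar), 5% Rh/Al2O3, EtOH, 50 °C; filter; then Boc2O, MeOH, 55 °C
Reagents that add atoms: di-tert-butyl dicarbonate, CC(C)(C)OC(=O)OC(=O)OC(C)(C)C
Why: Heterogeneous pyridine hydrogenation adds all four ring hydrogens (C2, C3, C4a, C8a) from the catalyst face opposite the pseudoaxial C5 side chain, giving the cis-fused ring with H2/H4a/H5/H8a all syn and the 3-OH cis to the 2-methyl group, and the amine is then capped as its carbamate (N-Boc protection).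

Step 10
Reactants: 19 (E)-hex-2-enal; 20 malonic acid
Product: 21 (2E,4E)-octa-2,4-dienoic acid
Conditions: pyridine, piperidine (cat.), 90 °C; aq HCl
Reagents that add atoms: none
Why: Knoevenagel–Doebner condensation with decarboxylation gives the thermodynamically preferred E,E-dienoic acid, as in the sorbic acid synthesis.

Step 11
Reactants: 18 tert-butyl (2S,3S,4aS,5S,8aR)-5-[(5R)-5-{[tert-butyl(dimethyl)silyl]oxy}octyl]-3-hydroxy-2-methyloctahydroquinoline-1(2H)-carboxylate; 21 (2E,4E)-octa-2,4-dienoic acid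
Product: 22 tert-butyl (2S,3R,4aS,5S,8aR)-5-[(5R)-5-{[tert-butyl(dimethyl)silyl]oxy}octyl]-2-methyl-3-{[(2E,4E)-octa-2,4-dienoyl]oxy}octahydroquinoline-1(2H)-carboxylate
Conditions: PPh3, DIAD, toluene, 0 °C → rt
Reagents that add atoms: none
Why: Mitsunobu esterification displaces the C3 oxyphosphonium by the dienoate with SN2 inversion (3S → 3R, trans to the 2-methyl group) in the same step that forms the ester, while the Boc group blocks N-acylation and aziridinium formation.

Step 12
Reactants: 22 tert-butyl (2S,3R,4aS,5S,8aR)-5-[(5R)-5-{[tert-butyl(dimethyl)silyl]oxy}octyl]-2-methyl-3-{[(2E,4E)-octa-2,4-dienoyl]oxy}octahydroquinoline-1(2H)-carboxylate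
Product: 23 lepadin H
Conditions: TFA/CH2Cl2/H2O (10:10:1), 0 °C → rt; aq NaHCO3
Reagents that add atoms: none
Why: Acidolysis removes the Boc carbamate and the secondary TBS ether in one operation without touching the dienoate ester or any stereocentre.

## Compound list

1 | (R)-2-propyloxirane [(R)-1,2-epoxypentane] | CCC[C@@H]1CO1 | starting material
2 | allylmagnesium bromide | C=CC[Mg]Br | starting material
3 | (R)-oct-7-en-4-ol | C=CCC[C@H](O)CCC | intermediate
4 | tert-butyl(dimethyl){[(4R)-oct-7-en-4-yl]oxy}silane | C=CCC[C@H](O[Si](C)(C)C(C)(C)C)CCC | intermediate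
5 | chlorobis(cyclopentadienyl){(5R)-5-[(tert-butyldimethylsilyl)oxy]octyl}zirconium | Cl[Zr](CCCC[C@H](O[Si](C)(C)C(C)(C)C)CCC)(C1C=CC=C1)C1C=CC=C1 | intermediate
6 | {[(4R)-8-bromooctan-4-yl]oxy}(tert-butyl)dimethylsilane | BrCCCC[C@H](O[Si](C)(C)C(C)(C)C)CCC | intermediate
7 | hex-5-enoic acid | C=CCCCC(=O)O | starting material
8 | DL-alanine ethyl ester hydrochloride | CCOC(=O)C(C)N.Cl | starting material
9 | ethyl N-(hex-5-enoyl)-DL-alaninate | C=CCCCC(=O)NC(C)C(=O)OCC | intermediate
10 | 5-ethoxy-4-methyl-2-(pent-4-en-1-yl)-1,3-oxazole | C=CCCCc1nc(C)c(OCC)o1 | intermediate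
11 | (E)-1,4-dibromobut-2-ene | BrC/C=C/CBr | starting material
12 | 2-[(4E)-6-bromohex-4-en-1-yl]-5-ethoxy-4-methyl-1,3-oxazole | BrC/C=C/CCCc1nc(C)c(OCC)o1 | intermediate
13 | bromo{(5R)-5-[(tert-butyldimethylsilyl)oxy]octyl}magnesium | Br[Mg]CCCC[C@H](O[Si](C)(C)C(C)(C)C)CCC | intermediate
14 | 2-[(4S,9R)-9-{[tert-butyl(dimethyl)silyl]oxy}-4-ethenyldodecyl]-5-ethoxy-4-methyl-1,3-oxazole | C=C[C@@H](CCCC[C@H](O[Si](C)(C)C(C)(C)C)CCC)CCCc1nc(C)c(OCC)o1 | intermediate
15 | (5S)-3-ethoxy-2-methyl-5-[(5R)-5-{[tert-butyl(dimethyl)silyl]oxy}octyl]-3,4,4a,5,6,7,8,8a-octahydro-3,8a-epoxyquinoline (bridge diastereomers, new centres not defined) | CCOC12CC3[C@@H](CCCC[C@H](O[Si](C)(C)C(C)(C)C)CCC)CCCC3(O1)N=C2C | intermediate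
16 | (5S)-5-[(5R)-5-{[tert-butyl(dimethyl)silyl]oxy}octyl]-2-methyl-5,6,7,8-tetrahydroquinolin-3-ol | Cc1nc2CCC[C@H](CCCC[C@H](O[Si](C)(C)C(C)(C)C)CCC)c2cc1O | intermediate
17 | (2S,3S,4aS,5S,8aR)-5-[(5R)-5-{[tert-butyl(dimethyl)silyl]oxy}octyl]-2-methyldecahydroquinolin-3-ol | O[C@H]1C[C@H]2[C@@H](CCCC[C@H](O[Si](C)(C)C(C)(C)C)CCC)CCC[C@H]2N[C@H]1C | intermediate
18 | tert-butyl (2S,3S,4aS,5S,8aR)-5-[(5R)-5-{[tert-butyl(dimethyl)silyl]oxy}octyl]-3-hydroxy-2-methyloctahydroquinoline-1(2H)-carboxylate | O[C@H]1C[C@H]2[C@@H](CCCC[C@H](O[Si](C)(C)C(C)(C)C)CCC)CCC[C@H]2N(C(=O)OC(C)(C)C)[C@H]1C | intermediate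
19 | (E)-hex-2-enal | CCC/C=C/C=O | starting material
20 | malonic acid | OC(=O)CC(=O)O | starting material
21 | (2E,4E)-octa-2,4-dienoic acid | CCC/C=C/C=C/C(=O)O | intermediate
22 | tert-butyl (2S,3R,4aS,5S,8aR)-5-[(5R)-5-{[tert-butyl(dimethyl)silyl]oxy}octyl]-2-methyl-3-{[(2E,4E)-octa-2,4-dienoyl]oxy}octahydroquinoline-1(2H)-carboxylate | CCC/C=C/C=C/C(=O)O[C@@H]1C[C@H]2[C@@H](CCCC[C@H](O[Si](C)(C)C(C)(C)C)CCC)CCC[C@H]2N(C(=O)OC(C)(C)C)[C@H]1C | intermediate
23 | lepadin H, (2S,3R,4aS,5S,8aR)-5-[(5R)-5-hydroxyoctyl]-2-methyldecahydroquinolin-3-yl (2E,4E)-octa-2,4-dienoate | CCC/C=C/C=C/C(=O)O[C@@H]1C[C@H]2[C@@H](CCCC[C@H](O)CCC)CCC[C@H]2N[C@H]1C | target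

## Step count and risks

Total step count: 12.
Longest linear sequence: 8 steps (1, 2, 3, 7, 8, 9, 11, 12; the branch 4, 5, 6, 7, 8, 9, 11, 12 is equally long).

The three steps most likely to fail:

Step 7 (asymmetric allylic alkylation). The Lewis-basic oxazole may erode the Cu/Taniaphos selectivity, the minor Z isomer of 12 lowers the dr, and the C5 epimer cannot be separated because the two stereocentres are remote. The fallback builds the heterocycle only after the stereocentre; it sets out from 7 and comes back at 14. Fischer esterification of 7 (MeOH, cat. H2SO4) gives methyl hex-5-enoate F1. Cross-metathesis of F1 with 11 gives methyl (5E)-7-bromohept-5-enoate F2, in which the ester is a documented spectator in Cu-catalysed allylic alkylation. Alkylation of F2 with 13 under the step 7 conditions gives methyl (5S,10R)-10-{[tert-butyl(dimethyl)silyl]oxy}-5-ethenyltridecanoate F3. Saponification (LiOH, THF/H2O) gives (5S,10R)-10-{[tert-butyl(dimethyl)silyl]oxy}-5-ethenyltridecanoic acid F4. EDC coupling with 8 gives ethyl N-[(5S,10R)-10-{[tert-butyl(dimethyl)silyl]oxy}-5-ethenyltridecanoyl]-DL-alaninate F5. Cyclodehydration with POCl3/Et3N (basic, so the TBS ether survives) gives 14.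

Step 8 (intramolecular Kondrat'eva cycloaddition). An unactivated terminal alkene meets an electron-rich alkoxyoxazole, so about 200 °C is needed and oxazole decomposition may compete. The fallback activates the dienophile with a traceless group; it sets out from 14 and comes back at 16. Cross-metathesis of the vinyl group of 14 with acrylic acid (Hoveyda–Grubbs II, CH2Cl2, 40 °C) gives (2E,4S,9R)-9-{[tert-butyl(dimethyl)silyl]oxy}-4-[3-(5-ethoxy-4-methyl-1,3-oxazol-2-yl)propyl]dodec-2-enoic acid F6. The unsaturated acid is an electron-poor partner matched to the alkoxyoxazole, so the cycloaddition should run near 110 °C in toluene. After bridge opening and loss of ethanol, the 3-oxo tautomer is a β-keto acid that decarboxylates, giving 16.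

Step 9 (pyridine hydrogenation). Facial selectivity relative to C5 and cis ring fusion may be incomplete. The free 3-hydroxypyridine can also reduce through its keto tautomer (scrambling C3) or lose oxygen by hydrogenolysis. The fallback blocks the keto pathway; it sets out from 16 and comes back at 18. Silylation of the phenol (TESCl, imidazole, CH2Cl2) gives (5S)-5-[(5R)-5-{[tert-butyl(dimethyl)silyl]oxy}octyl]-2-methyl-3-[(triethylsilyl)oxy]-5,6,7,8-tetrahydroquinoline F7, which cannot tautomerise to a piperidin-3-one and resists C–O cleavage, so C3 is set by syn addition with the other ring centres. Hydrogenation over Rh followed by Boc2O gives tert-butyl (2S,3S,4aS,5S,8aR)-5-[(5R)-5-{[tert-butyl(dimethyl)silyl]oxy}octyl]-2-methyl-3-[(triethylsilyl)oxy]octahydroquinoline-1(2H)-carboxylate F8. Selective removal of the TES ether (PPTS, MeOH, 0 °C; the secondary TBS ether stays) gives 18.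

Further compounds

F1 | step 7 | methyl hex-5-enoate | C=CCCCC(=O)OC
F2 | step 7 | methyl (5E)-7-bromohept-5-enoate | BrC/C=C/CCCC(=O)OC
F3 | step 7 | methyl (5S,10R)-10-{[tert-butyl(dimethyl)silyl]oxy}-5-ethenyltridecanoate | C=C[C@@H](CCCC[C@H](O[Si](C)(C)C(C)(C)C)CCC)CCCC(=O)OC
F4 | step 7 | (5S,10R)-10-{[tert-butyl(dimethyl)silyl]oxy}-5-ethenyltridecanoic acid | C=C[C@@H](CCCC[C@H](O[Si](C)(C)C(C)(C)C)CCC)CCCC(=O)O
F5 | step 7 | ethyl N-[(5S,10R)-10-{[tert-butyl(dimethyl)silyl]oxy}-5-ethenyltridecanoyl]-DL-alaninate | C=C[C@@H](CCCC[C@H](O[Si](C)(C)C(C)(C)C)CCC)CCCC(=O)NC(C)C(=O)OCC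
F6 | step 8 | (2E,4S,9R)-9-{[tert-butyl(dimethyl)silyl]oxy}-4-[3-(5-ethoxy-4-methyl-1,3-oxazol-2-yl)propyl]dodec-2-enoic acid | OC(=O)/C=C/[C@@H](CCCC[C@H](O[Si](C)(C)C(C)(C)C)CCC)CCCc1nc(C)c(OCC)o1
F7 | step 9 | (5S)-5-[(5R)-5-{[tert-butyl(dimethyl)silyl]oxy}octyl]-2-methyl-3-[(triethylsilyl)oxy]-5,6,7,8-tetrahydroquinoline | CC[Si](CC)(CC)Oc1cc2c(nc1C)CCC[C@@H]2CCCC[C@H](O[Si](C)(C)C(C)(C)C)CCC
F8 | step 9 | tert-butyl (2S,3S,4aS,5S,8aR)-5-[(5R)-5-{[tert-butyl(dimethyl)silyl]oxy}octyl]-2-methyl-3-[(triethylsilyl)oxy]octahydroquinoline-1(2H)-carboxylate | CC[Si](CC)(CC)O[C@H]1C[C@H]2[C@@H](CCCC[C@H](O[Si](C)(C)C(C)(C)C)CCC)CCC[C@H]2N(C(=O)OC(C)(C)C)[C@H]1C
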